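A percentage point of the charge was my unit, and in it the two runs can be pooled.

| setting | south-west | north-west | flask |
|---|---|---|---|
| left-handed substrate | 0.050 M | 0.034 M | 0.050 M |
| right-handed substrate | 0.050 M | 0.034 M | 0.050 M |
| reagent | 0.11 M | 0.11 M | 0.110 M |
| free catalyst | 2.7 mM | 2.7 mM | 2.7 mM |
| racemization catalyst | 1.2 mM | 1.2 mM | 1.2 mM |
| remark | the very flask that is asked about, followed so far | run made earlier |  |
| time |  |  | 6.0 h |

| run | time / h | left-handed product / % | right-handed product / % |
|---|---|---|---|
| south-west | 0.133 | 5.3 | 2.4 |
| south-west | 0.333 | 13.1 | 5.0 |
| south-west | 0.667 | 21.2 | 6.9 |
| south-west | 1.00 | 27.2 | 10.9 |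
| south-west | 1.33 | 31.1 | 12.8 |
| south-west | 2.00 | 38.4 | 15.9 |
| south-west | 2.50 | 41.5 | 17.9 |
| north-west | 0.333 | 14.0 | 5.1 |
| north-west | 0.667 | 20.9 | 8.2 |
| north-west | 1.00 | 29.0 | 11.9 |
| north-west | 1.33 | 33.8 | 13.9 |
| north-west | 1.50 | 36.0 | 15.0 |
| north-west | 2.00 | 40.5 | 17.8 |
| north-west | 2.50 | 44.1 | 19.8 |

(standard deviation of a reading: 0.5 percentage points)

- left-handed product and right-handed product together, in percent of the left-handed substrate and right-handed substrate charged together, at 6.0 h
- excess of left-handed product over right-handed product in the product at 6.0 h
- whether the exchange between left-handed substrate and right-handed substrate keeps pace with the reaction: how far the product's excess at 6.0 h gets from its value without exchange to its value with instant exchange (above 80 % keeps pace, below 20 % hardly takes part, else lags behind)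

- free catalyst is single-handed; left-handed substrate and right-handed substrate are mirror images of each other, charged as a racemate, each of them at the stated concentration
- the analysis behind the earlier runs scatters by 0.5 percentage points, standard deviation
- an excess is the difference of the two amounts in percent of their sum
- an excess is below zero if the other one leads

I assumed that both hands meet the same reagent and free catalyst, so these cancel. The ratio in which product forms at any moment is then a constant times the ratio of two amounts, left-handed substrate over right-handed substrate. That constant is the selectivity factor, which I read as left-handed over right-handed product at 0.333 h, pooled over both runs, when the two substrates still stood close: 2.68.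

From 1.33 h to 2.50 h the two runs together added product at 1.88 left to right, so I read the substrate ratio there as 0.701. Without exchange, the balance of the south-west flask at 2.00 h gives 0.340, and instant exchange means 1. My reckoning therefore put the substrate ratio 54.7 % of the way between them: the exchange lags behind.

The forecast gave 79 %, an excess of 38 % and lags behind, holding that “Exchange is therefore real but finite”.

The south-west flask gave 78.6 %, an excess of 34.0 % and lags behind, 41 % of the way.

    reagent + free catalyst + left-handed substrate → free catalyst + left-handed product (k = 52.7 /M²/min)
    reagent + free catalyst + right-handed substrate → free catalyst + right-handed product (k = 17.3 /M²/min)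
    left-handed substrate + racemization catalyst ⇌ right-handed substrate + racemization catalyst, rate k3*[racemization catalyst]*[left-handed substrate] forward; the back reaction follows from the equilibrium constant (k = 13.0 /M/min)
    2 racemization catalyst → spent catalyst A (k = 13.6 /M/min)
    reagent + racemization catalyst → spent catalyst B (k = 0.0525 /M/min)

Set as an excess, my read selectivity factor 2.68 is 45.7 %, a reading with its scatter. The excess of the south-west flask's product stood at 45.8 % at 0.600 h and at 34.0 % at 6.00 h, when that flask held 5.95 % left-handed and 15.5 % right-handed substrate. A neighbour flask charged with 6.8 × 10⁻⁴ M of free catalyst held 20.3 % and 31.9 % at that time, and its excess of 42.6 % stood closer to that reading than the south-west flask's, at 47.8 % of product.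

(The data stem from a simulated flask with constants of no real substance; the scatter is artificial.)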